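In a one-step world substrate goes to product and nothing comes back, so each minute takes the same share of what is left, and the bench rule is that a few half-lives empty the flask.

| setting | oak | elm | flask |
|---|---|---|---|
| substrate | 0.16 M | 0.24 M | 0.16 M |
| free enzyme | 0.01 mol% | 0.01 mol% | 0.01 mol% |
| temperature | 20 °C | 20 °C | 20 °C |
| remark | the very flask that is asked about, followed so far | run made earlier |  |
| time |  |  | 50 min |

- oak (time / min: product / %, substrate / %): 4.00: 15.9, 84.9; 10.0: 30.7, 71.7; 20.0: 35.9, 61.7; 30.0: 38.3, 61.2
- elm (time / min: product / %, substrate / %): 1.33: 6.4, 92.7; 2.50: 12.5, 86.1; 4.00: 19.2, 81.5; 5.00: 21.8, 77.6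

(standard deviation of a reading: 1 percentage point)

- product that was removed still counts
- the analysis behind the earlier runs scatters by 1 percentage point, standard deviation
- the earlier runs do not show what temperature does; that part of a forecast is a guess
- additions bring no volume worth counting

- Saturday's: at 50 min take out 90% of the product then present, then wait 1.5 h
- Monday's: at 50 min add free enzyme, 100% of the amount charged, then wait 1.5 h
- Friday's: at 50 min raise the temperature by 25 K, then wait 1.5 h
- Sunday's: change nothing and wait 1.5 h more

1. product, in percent of the substrate first charged, at 50 min
2. the remedy with the largest gain of product, or "none" below 2 percentage points (Saturday's / Monday's / Friday's / Sunday's / none)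
3. product present, with what was taken out counted in, in percent of the substrate first charged, after Saturday's
4. product present, with what was taken out counted in, in percent of the substrate first charged, after Friday's

I try the rule on oak, the asked flask followed so far. Its reading at 4.00 min leaves 84.9% substrate, which gives a first-order constant of 0.0409 min⁻¹ and a half-life of 16.9 min. The rule then leaves 29.3% at 30.0 min, but oak reads 61.2%, which is more. The border shows in a ratio: c(product)/c(substrate) in oak climbs to 0.582 at 20.0 min and 0.626 at 30.0 min, while substrate moves by 0.5 percentage points between those readings, less than the scatter of 1 point. So I freeze it and name it the plateau ratio Q: c(product)/c(substrate) once readings stop moving at a given temperature, the apparent equilibrium constant of a reversible reaction. Elm ends at 0.281, lower than Q, so it shows no plateau.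

A dead enzyme gives the same flat readings, so Q is a bet on equilibrium. With that bet, product at 50 min is Q/(1+Q), or 38.5%. Saturday's removes 34.6%, the remaining 65.4% splits again by Q, and the total with the removed product is 59.8%.

The forecast gives 39.5% (38% to 41.5%), slightly above my figure. It names Saturday's, with 59% (40% to 63%) after Saturday's and 41% (37% to 47%) after Friday's. Its words are: “I lean modestly towards equilibrium”.

The flask gives 39.9%, and Saturday's gives 61.5%, the largest gain at 22 points, while Friday's gives 38.0%. The equations are these:

    free enzyme → unfolded enzyme (k = 0.00621 min⁻¹, Ea = 230 kJ mol⁻¹)
    substrate + free enzyme ⇌ complex (K = 5.20 M⁻¹, k = 33700 M⁻¹ s⁻¹, Ea = 10.0 kJ mol⁻¹, ΔH = −67.0 kJ mol⁻¹)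
    complex ⇌ free enzyme + product (K = 0.128 M, k = 1080 min⁻¹, Ea = 56.0 kJ mol⁻¹, ΔH = 6.00 kJ mol⁻¹)
    (constants at 20 °C)

At 50.0 min the flask still holds 54.5% of its catalyst as free enzyme, and c(product)/c(substrate) stands at 0.664. Q as read puts product at 38.5% on a plateau. The neighbour flask with 0.040 M of substrate, at the same loading and time, has 35.2% product beside 64.8% substrate, so its ratio, lower than Q, is 0.543.

The data are calculated for an exercise; scatter was added.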